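**Numbering convention.** Eremophilane numbering is used throughout. Ring A is C1–C5 plus C10; ring B is C5–C10. C14 is the methyl on C5, C15 the methyl on C4, C11–C13 the isopropenyl group on C7. β is the face of C14.

## Analysis of the target

The target is 9β-angeloyloxy-3α-senecioyloxy-10βH-eremophil-11-en-8-one, (3R,4R,5R,7R,9R,10S): a cis-fused decalin with a 5β-methyl on the quaternary ring-fusion carbon C5 and a 10β-hydrogen. Ring A carries four contiguous stereocenters, C3 (α-oxygen, senecioate), C4 (β-methyl), C5 and C10, and none of them can be corrected later by epimerisation. Ring B carries the C8 ketone between C7 (β-isopropenyl) and C9 (β-angelate); both centres are epimerisable, and both are equatorial in the chair–chair conformer in which the C3 and C4 substituents are equatorial, so they can be relayed from ring A. The sensitive groups are the β,γ-unsaturated ketone (the isopropenyl double bond migrates easily into conjugation), the α-acyloxy ketone, the angelate (Z to E isomerisation), the senecioate (deconjugation), and the presence of two different esters on two secondary alcohols. The hard part is the quaternary C5 next to C4 with the two methyl groups cis, the C3 oxygen trans to C15, and the cis ring fusion, all in one absolute sense. The feature this route uses: atoms C15–C4=C5(C14)–C6 are the carbon skeleton of (E)-2-methylbut-2-enal, whose E geometry already holds the cis relation of C14 and C15, and C3–C2–C1–C10 is a diene. Ring A with the whole stereotetrad C3/C4/C5/C10 is therefore one Diels–Alder reaction away, if the C3 oxygen is carried as a C–B bond so that the electronically preferred regiochemistry is the required one.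

## Retrosynthetic reasoning

**24 from 23 (C6–H and C7–H).** The last step is a 1,4-reduction of the cross-conjugated dienone 23. The isomerisation-prone β,γ-unsaturated ketone then exists only in the final, neutral step, and C7 is set by protonation of an enolate whose conformation is already fixed by ring A.

**23 from 20 and 21; 20 from 18; 18 from 16 and 17 (two C–O ester bonds and the C9–O bond).** In dienone 18, C9 is the only enolisable carbon, so the C9 oxygen can be introduced regiospecifically by enolate oxidation. The two esters are put on one after the other, each as soon as its hydroxyl exists, so no protecting group is needed on ring A or on C9.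

**16 from 13 (C6=C7 bond, ring B; C3–O from C3–B).** Ring B is closed by an intramolecular aldol condensation between the C6 aldehyde and the α-carbon (C7) of the dienamine of the C8 enone. The aldehyde oxygen leaves by dehydration, so C6 needs no separate deoxygenation, and the isopropenyl group is generated in the same event. The C3 hydroxyl appears by oxidation of the C–B bond with retention.

**13 from 10 through 12 and 11 (adjustments).** These are saturation of C1=C2, removal of the silyl group and oxidation of the C8 carbinol. The carbinol is kept protected up to here because a ketone at C8 next to the C9 methylene and the diene would isomerise.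

**10 from 8 and 9 (C3–C4 and C5–C10, ring A).** This is the key disconnection. It cuts ring A into tiglic aldehyde 9 and the (E,E)-dienyl boronate 8. The forward Diels–Alder reaction has to set C3, C4, C5 and C10 together, with the formyl group endo and on one enantioface. The precursors are achiral 9 and an acyclic diene whose only stereocentre (C8) is irrelevant.

**8 from 5 and 6 (C1–C2); 5 from 4; 4 from 1 and 2 (C8–C9).** The diene is assembled by hydroboration of the terminal alkyne of 5 and sp2–sp2 coupling with the bromovinyl boronate 6. The alkyne 5 comes from propargylation of 3-methylbut-2-enal 1 with 2. The fifteen skeletal carbons are thus: C7, C8, C11–C13 from 1; C9, C10, C1 from 2; C2, C3 from 6; C4, C5, C6, C14, C15 from 9.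

## Alternatives that were turned down

**Alternative 1:** the textbook route, Robinson annulation. Disconnection: C5–C6 and C9–C10. Forward key step: Michael addition of cyclohexanone A1 to a vinyl ketone and aldol condensation to enone A2. Turned down because A1 already needs the C3/C4 stereocentres made one by one before the annulation. The Michael acceptor then has to approach C5 next to the C4 methyl group, which favours the trans and not the cis arrangement of C14 and C15. The ring fusion, C7 and C9 still have to be set afterwards, so the stereocentres are introduced singly over a long sequence with no step that secures the quaternary centre and its neighbours together.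

**Alternative 2:** skeletal rearrangement from an aromatic ring A. Disconnection: C5–C6 by an anionic oxy-Cope rearrangement. Forward key step: Birch reduction of a trisubstituted anisole, Diels–Alder reaction with a ketene equivalent and addition of a vinyl metal would give bicyclic carbinol A3, whose potassium alkoxide would rearrange to cis-decalin A4. The mapping is attractive: the arene supplies C1–C5, C10, both methyl groups and the C3 oxygen, and the rearrangement makes the quaternary C5 and the cis fusion. It was turned down on stereochemical grounds:
- In A4, C4 is an enol ether carbon and C7 and C9 flank a ketone, so all three are set by protonation or enolate chemistry on a flexible cis-decalin. That decalin has two chair–chair conformers, each with its own all-equatorial set (4β/7β/9β or 4α/7α/9α), so there is no thermodynamic or kinetic reference for C4.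
- A substituent that could serve as reference (an oxygen at C9 placed on the rigid bicyclic ketone) would sit on the face from which the vinyl nucleophile must enter.
- The C3 ketone would be reduced from the face opposite to the axial C14, giving the wrong (axial) alcohol.
- A separate asymmetric step would be needed for absolute control.

**Alternative 3:** intramolecular Diels–Alder reaction closing both rings. Disconnection: C3–C4 and C5–C10 with ring B as the tether. Forward key step: thermal cyclisation of trienone A5 to A6, which would set the same four centres and carry the senecioate from the start. Turned down for three reasons. The only position from which the tigloyl dienophile can be activated inside the tether is C6, so A6 has a ketone at C6 that must be removed while C8 must be oxidised and C7 and C9 functionalised. The oxygen-bearing diene terminus C3 has to bond to the electrophilic carbon C4, against the polarisation of a 1-acyloxy diene, so rate and endo selectivity rest on the tether alone. And the acyclic precursor with a Z/E-defined dienyl ester is itself long to make. The intermolecular version chosen here keeps the stereochemical logic, has matched polarity, and leaves C6 as an aldehyde that is consumed productively.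

Key step: step 4

**Remarks on the chemistry (assumptions).**
- Compound 6 and both enantiomers of α,α-diphenylprolinol are taken as commercial.
- The carbinol carbon C8 of 4, 5, 7, 8, 10, 11 and 12 is racemic and becomes the ketone carbon in step 7; these compounds are carried as pairs of C8 epimers and their SMILES leave C8 undefined.
- The oxazaborolidinium ion made from (R)-α,α-diphenylprolinol is assumed, by the usual model for 2-substituted enals (formyl C–H···O contact, enal stacked on the near phenyl ring), to leave the C5 Si face of 9 open; if the sense of induction were the opposite, the catalyst from the (S)-amino alcohol would be used with no other change.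

## Route

Step 1
Reactants: 1 3-methylbut-2-enal; 2 3-bromoprop-1-yne (propargyl bromide)
Product: 4 rac-6-methylhept-5-en-1-yn-4-ol, via allenylzinc bromide 3 (not isolated)
Conditions: Zn dust, THF, 0 °C → rt; aq NH4Cl
Reagents that add atoms: none
Why: Barbier-type propargylation; the allenylzinc species adds through its γ-carbon (SE2′) to the aldehyde carbonyl (1,2-addition) and gives the homopropargylic alcohol that holds C7–C13 and C9, C10, C1. The carbinol carbon (future C8) is left racemic because it becomes a ketone in step 7.

Step 2
Reactants: 4 rac-6-methylhept-5-en-1-yn-4-ol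
Product: 5 rac-tert-butyl(dimethyl)[(6-methylhept-5-en-1-yn-4-yl)oxy]silane
Conditions: TBSCl, imidazole, DMF, rt
Reagents that add atoms: tert-butyldimethylsilyl chloride, CC(C)(C)[Si](C)(C)Cl
Why: Standard silylation of a secondary alcohol; the ether keeps the hydroxyl away from the Lewis acid of step 4 and prevents a C8 ketone from isomerising the skipped diene.

Step 3
Reactants: 5 rac-tert-butyl(dimethyl)[(6-methylhept-5-en-1-yn-4-yl)oxy]silane; 6 2-[(E)-2-bromoethenyl]-6-methyl-1,3,6,2-dioxazaborocane-4,8-dione ((E)-2-bromovinylboronic acid MIDA ester)
Product: 8 2-[(1E,3E)-6-(tert-butyldimethylsilyloxy)-8-methylnona-1,3,7-trien-1-yl]-6-methyl-1,3,6,2-dioxazaborocane-4,8-dione, via alkenylboronic ester 7 (not isolated)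
Conditions: pinacolborane, Cp2Zr(H)Cl (5 mol %), CH2Cl2, rt; then 6, Pd(OAc)2 (3 mol %), 2-dicyclohexylphosphino-2′,6′-dimethoxybiphenyl (6 mol %), K3PO4 (anhydrous), THF, 45 °C
Reagents that add atoms: none
Why: Zirconium-catalysed syn hydroboration puts boron on the terminal alkyne carbon and fixes the E geometry of C10=C1; Suzuki–Miyaura coupling with the vinyl bromide of 6 under anhydrous base forms C1–C2 with retention at both alkenes, while the tetracoordinate boronate of 6 does not transmetalate and survives as the masked C3 hydroxyl.

Step 4
Reactants: 8 2-[(1E,3E)-6-(tert-butyldimethylsilyloxy)-8-methylnona-1,3,7-trien-1-yl]-6-methyl-1,3,6,2-dioxazaborocane-4,8-dione; 9 (E)-2-methylbut-2-enal (tiglic aldehyde)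
Product: 10 ring A aldehyde (Diels–Alder adduct: cyclohex-1-ene with 3α-boronate; 4β-methyl; 5β-methyl; 5α-formyl; 10β-H; side chain C9–C13 on C10; C8 epimers)
Conditions: 9 (2 equiv), B-(o-tolyl)oxazaborolidine from (R)-α,α-diphenylprolinol protonated with HNTf2 (20 mol %), CH2Cl2, −78 → −20 °C
Reagents that add atoms: none
Why: Concerted, asynchronous [4+2] cycloaddition of the Lewis-acid-bound s-trans enal 9 with the s-cis diene of 8; the closest known reaction types are the oxazaborolidinium-catalysed enantioselective Diels–Alder reaction of 2-substituted enals and the cycloaddition of 1-boryl and 1-silyl dienes used as masked 1-hydroxy dienes. Ring A is closed by an intermolecular six-membered cycloaddition that forms C3–C4 and C5–C10; ring B is not closed here. C4 and C5: the methyl groups C15 and C14 are cis in 9 and stay cis because addition to the dienophile is suprafacial. C3 and C10: with the formyl group endo, the two outside substituents of the (E,E)-diene (boron on C3, the chain on C10) end on the face of the formyl carbon C6, which is the 3α-boron, 10β-hydrogen arrangement. Absolute configuration: the catalyst holds the formyl group by B–O coordination and a formyl C–H···O contact and one phenyl ring covers the C5 Re face, so the diene adds to the C5 Si face and gives 5R. Regiochemistry: the largest LUMO coefficient of the complexed enal is at C4 and the most nucleophilic diene terminus is C3, because charge building up at C2 is stabilised by the adjacent electron-rich C–B σ bond of the tetracoordinate boronate and charge at C10 by the alkyl chain, and the bulky boronate also prefers C4 over the quaternary C5. The step needs endo over exo selectivity, which complexation of the formyl group should secure, reaction at the diene and not at the unconjugated trisubstituted alkene, and survival of the silyl ether and the boronate cage, both tolerant of boron Lewis acids at low temperature.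

Step 5
Reactants: 10 ring A aldehyde (Diels–Alder adduct)
Product: 11 saturated ring A aldehyde (cyclohexane with 3α-boronate; 4β-methyl; 5β-methyl; 5α-formyl; 10β-H; silyl ether side chain; C8 epimers)
Conditions: KO2CN=NCO2K, AcOH, MeCN–MeOH, rt
Reagents that add atoms: none
Why: Diimide formed in the flask transfers H2 in a concerted syn fashion to the unhindered cis-disubstituted ring alkene C1=C2; the trisubstituted side-chain alkene reacts far more slowly and the aldehyde, boronate and silyl ether are inert. No metal catalyst is used, so decarbonylation and allylic C–B or C–O hydrogenolysis cannot occur.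

Step 6
Reactants: 11 saturated ring A aldehyde
Product: 12 hydroxy aldehyde (as 11 with free C8 hydroxyl; C8 epimers)
Conditions: HF·pyridine, THF, 0 °C → rt
Reagents that add atoms: none
Why: Fluoride cleavage of the secondary silyl ether; acidic HF·pyridine is chosen because the boronate cage does not tolerate basic fluoride. Reversible closure of the alcohol onto the C6 aldehyde does not matter for step 7.

Step 7
Reactants: 12 hydroxy aldehyde
Product: 13 keto aldehyde (ring A with 5α-formyl and 10α-(4-methyl-2-oxopent-3-enyl) chain; 3α-boronate)
Conditions: MnO2, CH2Cl2, rt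
Reagents that add atoms: none
Why: MnO2 oxidises only the allylic alcohol, which gives the β,β-dimethyl enone and erases the racemic C8 centre; the non-allylic, non-enolisable C6 aldehyde is not touched.

Step 8
Reactants: 13 keto aldehyde
Product: 16 3α-hydroxy-10βH-eremophila-6,11-dien-8-one, via dienone boronate 14 (not isolated), via dienone boronic acid 15 (not isolated)
Conditions: pyrrolidine (0.3 equiv), AcOH (0.3 equiv), toluene, 50 °C; then 1 M aq NaOH, THF, rt; then NaBO3·4H2O, rt
Reagents that add atoms: sodium perborate, [Na+].[O-]OB=O
Why: Amine-catalysed intramolecular aldol condensation: the linear dienamine of the β,β-dimethyl enone attacks the non-enolisable C6 aldehyde through its α-carbon C7, the only mode that gives a six-membered ring, and dehydration gives the cross-conjugated dienone with the isopropenyl group already on C7. Hydroxide then frees the boronic acid and perborate oxidises the C–B bond with retention to the 3α-alcohol. Ring B is cis-fused because C6 and C9 were placed cis in step 4.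

Step 9
Reactants: 16 3α-hydroxy-10βH-eremophila-6,11-dien-8-one; 17 3-methylbut-2-enoyl chloride
Product: 18 3α-senecioyloxy-10βH-eremophila-6,11-dien-8-one
Conditions: 17, pyridine, 4-(dimethylamino)pyridine (cat.), CH2Cl2, 0 °C
Reagents that add atoms: none
Why: Acylation of the equatorial 3α-alcohol; pyridine instead of a stronger amine base avoids the vinylketene pathway that would deconjugate the senecioyl group.

Step 10
Reactants: 18 3α-senecioyloxy-10βH-eremophila-6,11-dien-8-one
Product: 20 9β-hydroxy-3α-senecioyloxy-10βH-eremophila-6,11-dien-8-one, via potassium dienolate 19 (not isolated)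
Conditions: KN(SiMe3)2, THF, −78 °C; then 2-(phenylsulfonyl)-3-phenyloxaziridine, −78 °C; aq NH4Cl
Reagents that add atoms: 2-(phenylsulfonyl)-3-phenyloxaziridine, O=S(=O)(c1ccccc1)N1OC1c1ccccc1
Why: C9 is the only enolisable carbon of the cross-conjugated dienone, so deprotonation is regiospecific; electrophilic hydroxylation of the enolate (a Rubottom-type outcome without peracid, so the isopropenyl group is safe) should occur on the β face, anti to C1 on the neighbouring C10. The 9β-alcohol is also the equatorial epimer.

Step 11
Reactants: 20 9β-hydroxy-3α-senecioyloxy-10βH-eremophila-6,11-dien-8-one; 21 (Z)-2-methylbut-2-enoic acid (angelic acid)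
Product: 23 9β-angeloyloxy-3α-senecioyloxy-10βH-eremophila-6,11-dien-8-one, via mixed anhydride 22 (not isolated)
Conditions: 21, 2,4,6-trichlorobenzoyl chloride, Et3N, toluene, rt; then 20, toluene, 80 °C
Reagents that add atoms: none
Why: Yamaguchi-type mixed-anhydride esterification; forming the anhydride first and acylating without free amine or nucleophilic catalyst is the established way to keep the Z geometry of the angeloyl group. The dienone has no epimerisable C7 and no migrating double bond, so it tolerates the heating.

Step 12
Reactants: 23 9β-angeloyloxy-3α-senecioyloxy-10βH-eremophila-6,11-dien-8-one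
Product: 24 9β-angeloyloxy-3α-senecioyloxy-10βH-eremophil-11-en-8-one (target)
Conditions: Cu(OAc)2·H2O (5 mol %), 1,2-bis(diphenylphosphino)benzene (5 mol %), HSiMe(OEt)2, t-BuOH, toluene, 0 °C → rt
Reagents that add atoms: none
Why: Copper hydride conjugate reduction: hydride goes to C6, the β-carbon of the dienone, while the two enoate esters react far more slowly. tert-Butanol protonates the copper dienolate at C7 (α, kinetic), which keeps the double bond in the isopropenyl position, and axial protonation from the α face of the ring-A-anchored chair puts the isopropenyl group equatorial (7β). The medium is neutral, so the finished β,γ-unsaturated α′-acyloxy ketone meets neither acid nor base.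

## Compound list

1 | 3-methylbut-2-enal | CC(C)=CC=O | starting material
2 | 3-bromoprop-1-yne (propargyl bromide) | C#CCBr | starting material
3 | propa-1,2-dienylzinc bromide (allenylzinc bromide) | C=C=C[Zn]Br | intermediate
4 | rac-6-methylhept-5-en-1-yn-4-ol | C#CCC(O)C=C(C)C | intermediate
5 | rac-tert-butyl(dimethyl)[(6-methylhept-5-en-1-yn-4-yl)oxy]silane | C#CCC(O[Si](C)(C)C(C)(C)C)C=C(C)C | intermediate
6 | 2-[(E)-2-bromoethenyl]-6-methyl-1,3,6,2-dioxazaborocane-4,8-dione | C[N+]12CC(=O)O[B-]1(/C=C/Br)OC(=O)C2 | starting material
7 | 2-[(1E)-4-(tert-butyldimethylsilyloxy)-6-methylhepta-1,5-dien-1-yl]-4,4,5,5-tetramethyl-1,3,2-dioxaborolane (C4 racemic) | CC1(C)OB(/C=C/CC(O[Si](C)(C)C(C)(C)C)C=C(C)C)OC1(C)C | intermediate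
8 | 2-[(1E,3E)-6-(tert-butyldimethylsilyloxy)-8-methylnona-1,3,7-trien-1-yl]-6-methyl-1,3,6,2-dioxazaborocane-4,8-dione (C6 racemic) | C[N+]12CC(=O)O[B-]1(/C=C/C=C/CC(O[Si](C)(C)C(C)(C)C)C=C(C)C)OC(=O)C2 | intermediate
9 | (E)-2-methylbut-2-enal (tiglic aldehyde) | C/C=C(\C)C=O | starting material
10 | ring A aldehyde, Diels–Alder adduct (target numbering): cyclohex-1-ene with 3α-(N-methyliminodiacetato)boryl, 4β-methyl, 5β-methyl, 5α-formyl (C6), 10β-H; C10 carries the 2-(tert-butyldimethylsilyloxy)-4-methylpent-3-enyl chain (C9, C8, C7, C11–C13); both C8 epimers | O=C[C@@]1(C)[C@H](C=C[C@@H]([B-]23OC(=O)C[N+]2(C)CC(=O)O3)[C@@H]1C)CC(O[Si](C)(C)C(C)(C)C)C=C(C)C | intermediate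
11 | saturated ring A aldehyde: as 10 with C1–C2 single bond; both C8 epimers | O=C[C@@]1(C)[C@H](CC[C@@H]([B-]23OC(=O)C[N+]2(C)CC(=O)O3)[C@@H]1C)CC(O[Si](C)(C)C(C)(C)C)C=C(C)C | intermediate
12 | hydroxy aldehyde: as 11 with free C8 hydroxyl; both C8 epimers | O=C[C@@]1(C)[C@H](CC[C@@H]([B-]23OC(=O)C[N+]2(C)CC(=O)O3)[C@@H]1C)CC(O)C=C(C)C | intermediate
13 | keto aldehyde: as 11 with the 4-methyl-2-oxopent-3-enyl chain on C10 (C8 ketone) | O=C[C@@]1(C)[C@H](CC[C@@H]([B-]23OC(=O)C[N+]2(C)CC(=O)O3)[C@@H]1C)CC(=O)C=C(C)C | intermediate
14 | 3α-(N-methyliminodiacetato)boryl-10βH-eremophila-6,11-dien-8-one (4β,5β-dimethyl) | C=C(C)C1=C[C@@]2(C)[C@H](CC[C@@H]([B-]34OC(=O)C[N+]3(C)CC(=O)O4)[C@@H]2C)CC1=O | intermediate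
15 | (8-oxo-10βH-eremophila-6,11-dien-3α-yl)boronic acid | C=C(C)C1=C[C@@]2(C)[C@H](CC[C@@H](B(O)O)[C@@H]2C)CC1=O | intermediate
16 | 3α-hydroxy-10βH-eremophila-6,11-dien-8-one | C=C(C)C1=C[C@@]2(C)[C@H](CC[C@@H](O)[C@@H]2C)CC1=O | intermediate
17 | 3-methylbut-2-enoyl chloride (senecioyl chloride) | CC(C)=CC(=O)Cl | starting material
18 | 3α-senecioyloxy-10βH-eremophila-6,11-dien-8-one | C=C(C)C1=C[C@@]2(C)[C@H](CC[C@@H](OC(=O)C=C(C)C)[C@@H]2C)CC1=O | intermediate
19 | potassium 8,9-dienolate of 18 | C=C(C)C1=C[C@@]2(C)[C@H](CC[C@@H](OC(=O)C=C(C)C)[C@@H]2C)C=C1[O-].[K+] | intermediate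
20 | 9β-hydroxy-3α-senecioyloxy-10βH-eremophila-6,11-dien-8-one | C=C(C)C1=C[C@@]2(C)[C@H](CC[C@@H](OC(=O)C=C(C)C)[C@@H]2C)[C@@H](O)C1=O | intermediate
21 | (Z)-2-methylbut-2-enoic acid (angelic acid) | C/C=C(/C)C(=O)O | starting material
22 | (Z)-2-methylbut-2-enoic 2,4,6-trichlorobenzoic anhydride | C/C=C(/C)C(=O)OC(=O)c1c(Cl)cc(Cl)cc1Cl | intermediate
23 | 9β-angeloyloxy-3α-senecioyloxy-10βH-eremophila-6,11-dien-8-one | C=C(C)C1=C[C@@]2(C)[C@H](CC[C@@H](OC(=O)C=C(C)C)[C@@H]2C)[C@@H](OC(=O)/C(C)=C\C)C1=O | intermediate
24 | (3R,4R,5R,7R,9R,10S)-9β-angeloyloxy-3α-senecioyloxy-10βH-eremophil-11-en-8-one | C=C(C)[C@H]1C[C@@]2(C)[C@H](CC[C@@H](OC(=O)C=C(C)C)[C@@H]2C)[C@@H](OC(=O)/C(C)=C\C)C1=O | target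

## Step count and least certain steps

Total step count: 12. Longest linear sequence: 12 steps (from 1 and 2 to 24); 6, 9, 17 and 21 are commercial and enter directly.

**Step 4 (key step).** Most likely to go wrong: a slow cycloaddition between a trisubstituted enal and a 1,4-disubstituted diene, so that the temperature has to be raised and endo and facial selectivity erode; the ester carbonyls of the boronate cage may also tie up part of the catalyst. Fallback, which moves absolute control from the catalyst to a separable stereocentre: it sets out from 4. Lipase-catalysed kinetic resolution (immobilised Candida antarctica lipase B, vinyl acetate, hexane) leaves (S)-6-methylhept-5-en-1-yn-4-ol F1 (which enantiomer is kept does not matter) and gives (R)-6-methylhept-5-en-1-yn-4-yl acetate F2. F1 is taken through steps 2 and 3 to the (S)-forms of 5 and 8. Cycloaddition with 9 under an achiral Lewis acid (EtAlCl2, 20 mol %, CH2Cl2, −78 °C) then gives 10 as its 8S epimer together with the ring-enantiomeric diastereomer F3, and the two are separated by chromatography. The route is rejoined at 10.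

**Step 8.** Most likely to go wrong: condensation through the α′-enamine (no productive ring size), retro-aldol loss of the isobutenyl unit once aqueous base is added too early, or stalling at the aldol stage. Fallback, ring B closed by an ene reaction instead of an aldol: it sets out from 11. Sc(OTf)3 (5 mol %, CH2Cl2, −40 °C) should trigger the intramolecular carbonyl-ene reaction of the C6 aldehyde with the trisubstituted alkene, giving the 6-hydroxy-7-isopropenyl silyl ether F4, with C6–C7 formed and the isopropenyl group created directly. syn-Dehydration with methyl N-(triethylammoniosulfonyl)carbamate gives the 6,11-diene silyl ether F5, HF·pyridine the dienol F6, and MnO2 oxidation returns to the route at 14, which is then treated with aqueous NaOH and NaBO3 as in the second half of step 8.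

**Step 12.** Most likely to go wrong: slow hydride transfer to the neopentyl β-carbon C6, protonation at C7 from the wrong face, or drift of the isopropenyl double bond into conjugation during work-up. Fallback, reduction before the C9 oxygen is present: it sets out from 18. LiBH(s-Bu)3 (THF, −78 °C, then t-BuOH) performs the 1,4-reduction on the more robust dienone and gives 3α-senecioyloxy-10βH-eremophil-11-en-8-one F8. Kinetic deprotonation at the C9 methylene (KN(SiMe3)2, −78 °C) and oxidation with 2-(phenylsulfonyl)-3-phenyloxaziridine give the 9β-hydroxy ketone F9, and esterification as in step 11 comes back to the route at 24.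

**Step 10.** Most likely to go wrong: attack of the oxidant on the α face of the enolate, or addition of the enolate to the sulfonimine formed from the oxidant. Fallback, radical α′-acyloxylation instead of enolate oxidation and esterification: it sets out from 18 and 21. Mn(OAc)3 in benzene at reflux with an excess of 21 should introduce the angeloyloxy group directly at C9 of the enone, under thermodynamic control of the C9 configuration, and comes back to the route at 23; no new compound is made (entry F0).

**Step 11.** Most likely to go wrong: Z to E isomerisation of the angeloyl group during activation, or slow acylation of the hindered α-hydroxy ketone. Fallback, the double bond of the ester is built after the acylation: it sets out from 20. Esterification with 2-[bis(2,2,2-trifluoroethoxy)phosphoryl]propanoic acid (N,N′-dicyclohexylcarbodiimide, CH2Cl2) gives the phosphonopropanoate F7. Still–Gennari olefination with acetaldehyde (KN(SiMe3)2, 18-crown-6, THF, −78 °C) forms the Z-trisubstituted alkene and comes back to the route at 23.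

## Further compounds

F1 | step 4 | (S)-6-methylhept-5-en-1-yn-4-ol | C#CC[C@H](O)C=C(C)C
F2 | step 4 | (R)-6-methylhept-5-en-1-yn-4-yl acetate | C#CC[C@@H](OC(C)=O)C=C(C)C
F3 | step 4 | diastereomer of 10 with enantiomeric ring A and (8S) side chain | O=C[C@]1(C)[C@@H](C=C[C@H]([B-]23OC(=O)C[N+]2(C)CC(=O)O3)[C@H]1C)C[C@H](O[Si](C)(C)C(C)(C)C)C=C(C)C
F4 | step 8 | 8-(tert-butyldimethylsilyloxy)-3α-(N-methyliminodiacetato)boryl-10βH-eremophil-11-en-6-ol (C6, C7, C8 mixtures) | C=C(C)C1C(O)[C@@]2(C)[C@H](CC[C@@H]([B-]34OC(=O)C[N+]3(C)CC(=O)O4)[C@@H]2C)CC1O[Si](C)(C)C(C)(C)C
F5 | step 8 | 8-(tert-butyldimethylsilyloxy)-3α-(N-methyliminodiacetato)boryl-10βH-eremophila-6,11-diene (C8 epimers) | C=C(C)C1=C[C@@]2(C)[C@H](CC[C@@H]([B-]34OC(=O)C[N+]3(C)CC(=O)O4)[C@@H]2C)CC1O[Si](C)(C)C(C)(C)C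
F6 | step 8 | 3α-(N-methyliminodiacetato)boryl-10βH-eremophila-6,11-dien-8-ol (C8 epimers) | C=C(C)C1=C[C@@]2(C)[C@H](CC[C@@H]([B-]34OC(=O)C[N+]3(C)CC(=O)O4)[C@@H]2C)CC1O
F0 | step 10 | none | none
F7 | step 11 | 9β-[2-[bis(2,2,2-trifluoroethoxy)phosphoryl]propanoyloxy]-3α-senecioyloxy-10βH-eremophila-6,11-dien-8-one | C=C(C)C1=C[C@@]2(C)[C@H](CC[C@@H](OC(=O)C=C(C)C)[C@@H]2C)[C@@H](OC(=O)C(C)P(=O)(OCC(F)(F)F)OCC(F)(F)F)C1=O
F8 | step 12 | 3α-senecioyloxy-10βH-eremophil-11-en-8-one | C=C(C)[C@H]1C[C@@]2(C)[C@H](CC[C@@H](OC(=O)C=C(C)C)[C@@H]2C)CC1=O
F9 | step 12 | 9β-hydroxy-3α-senecioyloxy-10βH-eremophil-11-en-8-one | C=C(C)[C@H]1C[C@@]2(C)[C@H](CC[C@@H](OC(=O)C=C(C)C)[C@@H]2C)[C@@H](O)C1=O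
A1 | alternative 1 | 4-(tert-butyldimethylsilyloxy)-2,3-dimethylcyclohexan-1-one (3,4-trans; C2 epimers) | O=C1CC[C@@H](O[Si](C)(C)C(C)(C)C)[C@H](C)C1C
A2 | alternative 1 | 3α-(tert-butyldimethylsilyloxy)-11,12,13-trinoreremophil-9-en-8-one | C1C[C@@]2(C)C(CC[C@@H](O[Si](C)(C)C(C)(C)C)[C@@H]2C)=CC1=O
A3 | alternative 2 | 1-methoxy-5,6-dimethyl-2-vinylbicyclo[2.2.2]oct-5-en-2-ol (vinyl syn to the C5=C6 bridge) | CC1=C(C)[C@@H]2CC[C@@]1(OC)[C@](O)(C=C)C2
A4 | alternative 2 | 3-methoxy-11,12,13-trinor-10βH-eremophil-3-en-8-one | C1C[C@@]2(C)[C@H](CCC(OC)=C2C)CC1=O
A5 | alternative 3 | (1E,3E,9E)-9-methyl-8-oxoundeca-1,3,9-trien-1-yl 3-methylbut-2-enoate | C/C=C(\C)C(=O)CCC/C=C/C=C/OC(=O)C=C(C)C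
A6 | alternative 3 | 3α-senecioyloxy-11,12,13-trinor-10βH-eremophil-1-en-6-one | C1C(=O)[C@@]2(C)[C@H](C=C[C@@H](OC(=O)C=C(C)C)[C@@H]2C)CC1
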